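**Plan**

- Retrosynthesis: the two phenolic benzyl ethers are cut last, and the C3 hydroxymethyl group is traced back through a formyl group to a vinyl group. The tetrahydrofuran ring (O1, C2 aryl, C3, C4 aroyl, C5 methylene) is then cut at O1–C5 and C3–C4 in one operation, giving vinyl epoxide 8 and aryl vinyl ketone 4, both made from aldehyde 1.
- Enabling feature: with the C3 substituent written as vinyl, O1–C2–C3 is an alkoxide next to an allylic carbon, i.e. the zwitterionic η3-allylpalladium alkoxide obtained by opening a 2-aryl-3-vinyloxirane. C5–C4–C(=O)Ar is an aryl vinyl ketone: its β-carbon C5 accepts the oxygen and its α-carbon C4, as the enolate, accepts the allyl terminus C3.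
- Forward: 1 → enone 4 (two steps); 1 → chlorohydrin 7 → cis epoxide 8; 8 + 4 → tetrahydrofuran 9 (the only ring-forming step); vinyl → CHO → CH2OH; hydrogenolysis.
- Stereochemistry: C2 comes from the reagent-controlled γ-chloroallylboration (isopinocampheyl groups of (−)-Ipc2BOMe). C3 and C4 are set trans,trans relative to C2 in the ring closure, and both stay thermodynamically correctable (C4 α to the ketone, C3 α to the aldehyde in 10).

Key step: step 5

Remark: compounds 1, 2, 5 and (−)-Ipc2BOMe are taken as commercial; ring atoms are numbered O1, C2 (aryl), C3 (hydroxymethyl), C4 (aroyl), C5 (CH2) throughout.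

**Route**

Step 1
Reactants: 1 3-(benzyloxy)-4-methoxybenzaldehyde; 2 vinylmagnesium bromide
Product: 3 rac-1-[3-(benzyloxy)-4-methoxyphenyl]prop-2-en-1-ol
Conditions: CH2=CHMgBr (1.2 equiv), THF, −78 °C to 0 °C; aq NH4Cl
Reagents that add atoms: vinylmagnesium bromide (compound 2), C=C[Mg]Br
Why: 1,2-addition of a vinyl Grignard reagent to the aromatic aldehyde should be fast and clean, and the racemic carbinol centre it creates is erased in step 2.

Step 2
Reactants: 3 rac-1-[3-(benzyloxy)-4-methoxyphenyl]prop-2-en-1-ol
Product: 4 1-[3-(benzyloxy)-4-methoxyphenyl]prop-2-en-1-one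
Conditions: MnO2 (activated, 10 equiv), CH2Cl2, rt; filtration through Celite, used at once
Reagents that add atoms: none
Why: MnO2 oxidation of a doubly activated (benzylic and allylic) alcohol proceeds under neutral heterogeneous conditions, so the polymerisation-prone aryl vinyl ketone should be obtained by filtration alone.

Step 3
Reactants: 1 3-(benzyloxy)-4-methoxybenzaldehyde; 5 allyl chloride
Product: 7 (1R,2R)-1-[3-(benzyloxy)-4-methoxyphenyl]-2-chlorobut-3-en-1-ol, via (Z)-chloroallylborane 6 (not isolated)
Conditions: allyl chloride, LiN(c-C6H11)2, (−)-Ipc2BOMe, Et2O/THF, −95 °C; BF3·OEt2, then 1, −95 °C; HOCH2CH2NH2 work-up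
Reagents that add atoms: allyl chloride (compound 5), C=CCCl
Why: asymmetric γ-chloroallylboration, in which α-lithiated allyl chloride is trapped by (−)-Ipc2BOMe as the (Z)-γ-chloroallylborane that adds to the Si face of the aldehyde through a chair Zimmerman–Traxler transition state, so the isopinocampheyl groups should set the (1R) carbinol centre and the Z geometry the syn chlorine.

Step 4
Reactants: 7 (1R,2R)-1-[3-(benzyloxy)-4-methoxyphenyl]-2-chlorobut-3-en-1-ol
Product: 8 (2R,3S)-2-[3-(benzyloxy)-4-methoxyphenyl]-3-ethenyloxirane (cis)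
Conditions: DBU (1.5 equiv), CH2Cl2, 0 °C to rt; filtration through basic alumina, used without chromatography
Reagents that add atoms: none
Why: intramolecular Williamson displacement (3-exo-tet, inversion at the chloride carbon) should convert the syn chlorohydrin into the cis vinyl epoxide without touching the benzylic stereocentre, under anhydrous basic conditions that the acid-labile electron-rich aryl epoxide tolerates.

Step 5
Reactants: 8 (2R,3S)-2-[3-(benzyloxy)-4-methoxyphenyl]-3-ethenyloxirane; 4 1-[3-(benzyloxy)-4-methoxyphenyl]prop-2-en-1-one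
Product: 9 [3-(benzyloxy)-4-methoxyphenyl]{(3S,4S,5S)-5-[3-(benzyloxy)-4-methoxyphenyl]-4-ethenyloxolan-3-yl}methanone
Conditions: Pd2(dba)3·CHCl3 (2.5 mol %), Xantphos (5.5 mol %), THF, 0 °C to rt, 4 (1.3 equiv) added over 1 h; then DBU (0.2 equiv), rt
Reagents that add atoms: none
Why: Zerovalent palladium ionises the allylic C–O bond of 8 with inversion to a zwitterion (a benzylic alkoxide carrying an η3-allylpalladium cation); the alkoxide adds to the unsubstituted β-carbon of 4 (oxa-Michael, forming O1–C5), and the resulting ketone enolate attacks the internal allyl terminus anti to the metal (forming C3–C4) and releases the catalyst. The closest known reaction type is the palladium-catalysed formal [3+2] cycloaddition of vinyl epoxides with Michael acceptors, α,β-unsaturated ketones included. The tetrahydrofuran ring, the only ring formed, closes by 5-exo attack of the enolate carbon on the allyl terminus, leaving the other two allyl carbons as the exocyclic vinyl group, whereas attack at the CH2 terminus or O-alkylation of the enolate would each need a seven-membered ring. C2 is the untouched benzylic centre of 8; C3 is controlled by C2, because the two faces of the allyl unit should interconvert by η3–η1–η3 isomerisation at the CH2 terminus faster than the bimolecular trapping (so the cis geometry of 8 is not inherited) and the closure that places aryl and vinyl trans on the forming ring is favoured; C4 is α to the ketone and is brought to the trans arrangement by the closing DBU equilibration. The step needs capture of the alkoxide by 4 to outrun hydride shift to an aryl ketone, and cyclisation to outrun enolate addition to a second molecule of 4, which the high electrophilicity of the unsubstituted aryl vinyl ketone, its slow addition and the intramolecular closing step should secure. Should some 2,3-cis isomer form, C3 becomes α to the formyl group in 10 and can be equilibrated there, so C2 alone ultimately dictates all three centres.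

Step 6
Reactants: 9 [3-(benzyloxy)-4-methoxyphenyl]{(3S,4S,5S)-5-[3-(benzyloxy)-4-methoxyphenyl]-4-ethenyloxolan-3-yl}methanone
Product: 10 (2S,3S,4S)-4-[3-(benzyloxy)-4-methoxybenzoyl]-2-[3-(benzyloxy)-4-methoxyphenyl]oxolane-3-carbaldehyde
Conditions: OsO4 (2 mol %), NaIO4 (4 equiv), 2,6-lutidine (2 equiv), 1,4-dioxane/H2O (3:1), rt; crude aldehyde taken on directly
Reagents that add atoms: osmium tetroxide, O=[Os](=O)(=O)=O (catalytic oxygen carrier); sodium periodate, [Na+].[O-]I(=O)(=O)=O (terminal oxidant that supplies the oxygen)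
Why: Lemieux–Johnson cleavage (catalytic dihydroxylation of the only alkene, then periodate glycol cleavage) should excise the terminal carbon while the 2,6-lutidine buffer protects the β-alkoxy aldehyde and the electron-rich arenes and benzyl ethers stay untouched, the trans,trans arrangement being the thermodynamic one at the now epimerisable C3.

Step 7
Reactants: 10 (2S,3S,4S)-4-[3-(benzyloxy)-4-methoxybenzoyl]-2-[3-(benzyloxy)-4-methoxyphenyl]oxolane-3-carbaldehyde
Product: 11 {(3S,4R,5S)-5-[3-(benzyloxy)-4-methoxyphenyl]-4-(hydroxymethyl)oxolan-3-yl}[3-(benzyloxy)-4-methoxyphenyl]methanone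
Conditions: NaBH4 (0.5 equiv), CH2Cl2/MeOH (3:1), −78 °C; aq NH4Cl at −78 °C
Reagents that add atoms: none
Why: chemoselective borohydride reduction at low temperature, in which the unhindered aliphatic aldehyde should be reduced far faster than the conjugated electron-rich aryl ketone, creates no stereocentre and disturbs none.

Step 8
Reactants: 11 {(3S,4R,5S)-5-[3-(benzyloxy)-4-methoxyphenyl]-4-(hydroxymethyl)oxolan-3-yl}[3-(benzyloxy)-4-methoxyphenyl]methanone
Product: 12 (3-hydroxy-4-methoxyphenyl)[(3S,4R,5S)-5-(3-hydroxy-4-methoxyphenyl)-4-(hydroxymethyl)oxolan-3-yl]methanone (CNP0234761.1)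
Conditions: H2 (1 atm), 10% Pd/C, EtOAc, rt, stopped at consumption of 11
Reagents that add atoms: none
Why: catalytic hydrogenolysis should cleave the two aryl benzyl ethers much faster than it reduces the electron-rich aryl ketone or the cyclic benzylic C–O bond, releasing both phenols with the three stereocentres intact.

**Compound list**

1 | 3-(benzyloxy)-4-methoxybenzaldehyde | COc1ccc(C=O)cc1OCc1ccccc1 | starting material
2 | vinylmagnesium bromide | C=C[Mg]Br | starting material
3 | rac-1-[3-(benzyloxy)-4-methoxyphenyl]prop-2-en-1-ol | COc1ccc(C(O)C=C)cc1OCc1ccccc1 | intermediate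
4 | 1-[3-(benzyloxy)-4-methoxyphenyl]prop-2-en-1-one | COc1ccc(C(=O)C=C)cc1OCc1ccccc1 | intermediate
5 | allyl chloride (3-chloroprop-1-ene) | C=CCCl | starting material
6 | [(Z)-3-chloroprop-2-en-1-yl]diisopinocampheylborane, isopinocampheyl groups from (−)-Ipc2BOMe (not isolated) | Cl/C=C\CB([C@@H]1C[C@@H]2C[C@H]([C@H]1C)C2(C)C)[C@@H]1C[C@@H]2C[C@H]([C@H]1C)C2(C)C | intermediate
7 | (1R,2R)-1-[3-(benzyloxy)-4-methoxyphenyl]-2-chlorobut-3-en-1-ol (syn) | COc1ccc([C@@H](O)[C@H](Cl)C=C)cc1OCc1ccccc1 | intermediate
8 | (2R,3S)-2-[3-(benzyloxy)-4-methoxyphenyl]-3-ethenyloxirane (cis) | COc1ccc([C@H]2O[C@H]2C=C)cc1OCc1ccccc1 | intermediate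
9 | [3-(benzyloxy)-4-methoxyphenyl]{(3S,4S,5S)-5-[3-(benzyloxy)-4-methoxyphenyl]-4-ethenyloxolan-3-yl}methanone (all-trans) | COc1ccc(C(=O)[C@@H]2CO[C@H](c3ccc(OC)c(OCc4ccccc4)c3)[C@H]2C=C)cc1OCc1ccccc1 | intermediate
10 | (2S,3S,4S)-4-[3-(benzyloxy)-4-methoxybenzoyl]-2-[3-(benzyloxy)-4-methoxyphenyl]oxolane-3-carbaldehyde | COc1ccc(C(=O)[C@@H]2CO[C@H](c3ccc(OC)c(OCc4ccccc4)c3)[C@H]2C=O)cc1OCc1ccccc1 | intermediate
11 | {(3S,4R,5S)-5-[3-(benzyloxy)-4-methoxyphenyl]-4-(hydroxymethyl)oxolan-3-yl}[3-(benzyloxy)-4-methoxyphenyl]methanone | COc1ccc(C(=O)[C@@H]2CO[C@H](c3ccc(OC)c(OCc4ccccc4)c3)[C@H]2CO)cc1OCc1ccccc1 | intermediate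
12 | (3-hydroxy-4-methoxyphenyl)[(3S,4R,5S)-5-(3-hydroxy-4-methoxyphenyl)-4-(hydroxymethyl)oxolan-3-yl]methanone | COc1ccc(C(=O)[C@@H]2CO[C@H](c3ccc(OC)c(O)c3)[C@H]2CO)cc1O | target

**Totals**

Total step count: 8. Longest linear sequence: 6 steps (steps 3, 4, 5, 6, 7, 8 from aldehyde 1).

**Steps most likely to fail**

Step 5. The failure process would be anionic oligomerisation of the vinyl ketone or hydride shift within the zwitterion outrunning the oxa-Michael and allylation sequence. The fallback replaces the simple enone by a doubly activated acceptor carrying a removable ester; it sets out from 1 and 8 and comes back at 9. Aldehyde 1 is homologated with ethyl diazoacetate (SnCl2 cat., CH2Cl2; Roskamp reaction) to ethyl 3-[3-(benzyloxy)-4-methoxyphenyl]-3-oxopropanoate F1. This is α-methylenated (paraformaldehyde, diisopropylammonium trifluoroacetate, THF, reflux) to ethyl 2-[3-(benzyloxy)-4-methoxybenzoyl]prop-2-enoate F2, used at once. F2 should undergo the classical Pd(PPh3)4-catalysed [3+2] cycloaddition with epoxide 8 in THF through a stabilised β-keto ester enolate, giving ethyl (4S,5S)-3-[3-(benzyloxy)-4-methoxybenzoyl]-5-[3-(benzyloxy)-4-methoxyphenyl]-4-ethenyloxolane-3-carboxylate F3 as a mixture at the quaternary carbon. Krapcho dealkoxycarbonylation (LiCl, wet DMSO, 130 °C) then removes the helper ester with thermodynamic protonation at C4 and returns to 9.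

Step 4. The failure process would be acid- or silica-induced opening or rearrangement of the electron-rich aryl epoxide during its formation and handling. The fallback avoids the epoxide; it sets out from 7 and comes back at 9. Chlorohydrin 7 is carboxylated and cyclised with inversion (Cs2CO3, CO2 at 1 atm, DMF, rt) to the stable, chromatographable (4R,5S)-4-[3-(benzyloxy)-4-methoxyphenyl]-5-ethenyl-1,3-dioxolan-2-one F4. Under the catalyst of step 5, F4 should lose CO2 on ionisation to give the same zwitterion and combine with 4 to give 9.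

Step 3. The failure process would be decomposition of the lithiated allyl chloride before capture by the borane, or insufficient facial selectivity with the electron-rich aldehyde. The fallback sets the benzylic centre by catalytic asymmetric epoxidation instead; it sets out from 1 and comes back at 9. Aldehyde 1 is olefinated with lithiated diethyl allylphosphonate (n-BuLi, THF/HMPA, −78 °C to rt) to (E)-1-[3-(benzyloxy)-4-methoxyphenyl]buta-1,3-diene F5. Shi epoxidation of its (E)-disubstituted styrenic alkene (D-fructose-derived ketone cat., Oxone (2KHSO5·KHSO4·K2SO4), K2CO3, MeCN/dimethoxymethane/aq buffer, 0 °C) should give (2R,3R)-2-[3-(benzyloxy)-4-methoxyphenyl]-3-ethenyloxirane F6. F6 has the same benzylic configuration as 8 and enters step 5 in its place, since both epoxides open to the same zwitterion, to give 9.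

**Further compounds**

F1 | step 5 | ethyl 3-[3-(benzyloxy)-4-methoxyphenyl]-3-oxopropanoate | CCOC(=O)CC(=O)c1ccc(OC)c(OCc2ccccc2)c1
F2 | step 5 | ethyl 2-[3-(benzyloxy)-4-methoxybenzoyl]prop-2-enoate | CCOC(=O)C(=C)C(=O)c1ccc(OC)c(OCc2ccccc2)c1
F3 | step 5 | ethyl (4S,5S)-3-[3-(benzyloxy)-4-methoxybenzoyl]-5-[3-(benzyloxy)-4-methoxyphenyl]-4-ethenyloxolane-3-carboxylate (both C3 epimers) | CCOC(=O)C1(C(=O)c2ccc(OC)c(OCc3ccccc3)c2)CO[C@H](c2ccc(OC)c(OCc3ccccc3)c2)[C@H]1C=C
F4 | step 4 | (4R,5S)-4-[3-(benzyloxy)-4-methoxyphenyl]-5-ethenyl-1,3-dioxolan-2-one (cis) | COc1ccc([C@H]2OC(=O)O[C@H]2C=C)cc1OCc1ccccc1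
F5 | step 3 | (E)-1-[3-(benzyloxy)-4-methoxyphenyl]buta-1,3-diene | COc1ccc(/C=C/C=C)cc1OCc1ccccc1
F6 | step 3 | (2R,3R)-2-[3-(benzyloxy)-4-methoxyphenyl]-3-ethenyloxirane (trans) | COc1ccc([C@H]2O[C@@H]2C=C)cc1OCc1ccccc1
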